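| setting | birch | cedar | larch | ash |
|---|---|---|---|---|
| first end groups | 0.0020 M | 0.0020 M | 0.0020 M (fed, over 32.0 s) | 0.0020 M |
| second end groups | 1.90 mM | 1.90 mM | 1.90 mM | 1.90 mM (fed, over 32.0 s) |
| remark | a single well-mixed tank run continuously and read at steady state, 40 s in it on average | everything together in a closed stirred flask, run for 40 s | all but first end groups at the start; first end groups goes in evenly over 32.0 s, the run ends at 40 s | all but second end groups at the start; second end groups goes in evenly over 32.0 s, the run ends at 40 s |
| time |  | 40 s | 40 s | 40 s |

    first end groups + second end groups ⇌ links (K1 = 13000 L mol⁻¹, k1 = 910 L mol⁻¹ s⁻¹)

- the stated concentrations are those of everything mixed, before any reaction; amounts are the same in each set-up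
- the feed brings no volume worth counting
- run time (cedar): 40 s

- the set-up with the highest amount of links at the outlet or at the end, in percent of the first end groups put in ("none" if the first two lie within 2 percentage points) (birch / cedar / larch / ash / none)
- amount of links at the outlet or at the end, in percent of the first end groups put in, birch
- amount of links at the outlet or at the end, in percent of the first end groups put in, cedar
- amount of links at the outlet or at the end, in percent of the first end groups put in, larch
- amount of links at the outlet or at the end, in percent of the first end groups put in, ash

The amounts were the same in each set-up, so I counted what stayed unlinked and took links as the rest of the charge of first end groups. Second end groups, the limiting reagent, were charged at 1.90 mM against 0.0020 M, so I kept [second end groups] below [first end groups] by that gap and solved one quadratic for each constant linking [links] to their product.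

My first extreme kept the way back and allowed unlimited time: the constant was 13000 L mol⁻¹, leaving 0.404 mM, or 20.2 % of the first end groups. My second was birch without the way back: the constant was the rate constant times the mean time, 36400 L mol⁻¹, leaving 0.273 mM, or 13.7 %.

In birch at steady state, links washed out per mean time equal net formation. The outlet ratio [links]/([first end groups][second end groups]), which I called the tank constant, therefore has as its reciprocal the sum of the reciprocals of those two constants: 9580 L mol⁻¹. It lay below both, so the quadratic left 0.455 mM in birch, or 22.8 %, which is more than either extreme left, and that gave 77.2 % links.

Near equilibrium I reckoned a relaxation rate of 0.714 s⁻¹, a relaxation time of 1.40 s. That is short against cedar's 40 s and against the 8.00 s that larch and ash stood after feeding. I therefore put cedar, larch and ash each at 79.8 %, tied within 2 percentage points.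

The forecast gave 77.3 % for birch, 79.8 %, 79.8 % and 79.8 % for cedar, larch and ash, and best none, holding of birch that “its 40 s mean residence time is long compared with the reaction time scale”.

The simulation gave 77.3 % for birch, 79.8 %, 79.8 % and 79.8 % for cedar, larch and ash, and best none. Birch held 4.55 × 10⁻⁴ M of first end groups and 3.55 × 10⁻⁴ M of second end groups throughout the tank. With the way back removed, the tank constant of birch becomes 36400 L mol⁻¹, which gives 86.3 % links, and that stands 8.7 points below the 95.0 % that the charge of second end groups allows. In the simulation without the way back, birch minus cedar came to −8.5 points.

The numbers come from no measurement; no experiment stands behind them.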